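The whole route rests on cutting two bonds of the tetrahydrofuran ring (O, C5, C6, C7, C8) at once: the ether bond O–C5 and the C6–Cl bond. This leaves a ten-membered carbocycle with a free tertiary C8 hydroxyl that is homoallylic to a C5=C6 alkene lying trans within the ring. Such an alkene shows its outer face to a reagent and its inner face to O8. One chloronium-triggered transannular etherification therefore joins the two fully substituted carbons C5 and C8, installs chlorine and sets C5 and C6. The precursor, with cyclohexenone, γ-lactone and (3Z)-alkene in place, is assembled from three fragments by Grignard addition, Mukaiyama aldol reaction and ring-closing metathesis.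

Key step: step 18

Remark on numbering (briarane locants, used for all intermediates): C1 = quaternary ring-fusion carbon (CH3 = C15); C2 = CH(OAc); C3=C4; C5 = carbon bearing C16H2OH; C6 = CHCl; C7 = lactone CH–O; C8 = ether carbon; C9 = CH(OAc); C10 = ring-fusion CH; C11 = C(=C20H2); C12, C13 = CH2; C14 = CH(OAc); C17 = CH(C18H3); C19 = lactone C=O.

Step 1
Reactants: 1 methacrolein; 2 (E)-1-(trimethylsilyloxy)buta-1,3-diene
Product: 4 (1R,2S)-2-hydroxy-1-methylcyclohex-3-ene-1-carbaldehyde, via silyl ether cycloadduct 3 (not isolated)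
Conditions: (R)-3,3-diphenyl-1-(o-tolyl)tetrahydro-1H,3H-pyrrolo[1,2-c][1,3,2]oxazaborole·HNTf2 (10 mol %), CH2Cl2, −78 °C; then citric acid, THF/H2O, 0 °C
Reagents that add atoms: none
Why: Catalytic enantioselective Diels–Alder reaction in which the 1-oxy diene gives the ortho adduct, the formyl-endo transition state places O14 cis to the formyl carbon C2, and the catalyst enantiomer that shields the enal face leading to ent-4 fixes C1 and C14 absolutely.

Step 2
Reactants: 4 (1R,2S)-2-hydroxy-1-methylcyclohex-3-ene-1-carbaldehyde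
Product: 5 (1S,6S)-6-[(1S)-1-hydroxyprop-2-en-1-yl]-6-methylcyclohex-2-en-1-ol
Conditions: vinylMgBr (3 equiv), THF/CH2Cl2, −78 → −40 °C
Reagents that add atoms: vinylmagnesium bromide C=C[Mg]Br
Why: Chelation-controlled Grignard addition in which the magnesium alkoxide of O14 binds the aldehyde oxygen in a six-membered chelate cis-fused to the carbocycle, so that the vinyl group enters from the convex, methyl-bearing face and sets C2 as in the target.

Step 3
Reactants: 5 (1S,6S)-6-[(1S)-1-hydroxyprop-2-en-1-yl]-6-methylcyclohex-2-en-1-ol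
Product: 6 (1S,6S)-6-[(1S)-1-acetoxyprop-2-en-1-yl]-6-methylcyclohex-2-en-1-yl acetate
Conditions: Ac2O, pyridine, DMAP (cat.), rt
Reagents that add atoms: acetic anhydride CC(=O)OC(C)=O
Why: Nucleophile-catalysed acylation installs the final C2 and C14 acetates early, and no stereocentre is touched.

Step 4
Reactants: 6 (1S,6S)-6-[(1S)-1-acetoxyprop-2-en-1-yl]-6-methylcyclohex-2-en-1-yl acetate
Product: 7 (1S,6S)-6-[(1S)-1-acetoxyprop-2-en-1-yl]-6-methyl-4-oxocyclohex-2-en-1-yl acetate
Conditions: Rh2(cap)4 (1 mol %), tBuOOH (5 equiv), K2CO3 (0.5 equiv), CH2Cl2, rt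
Reagents that add atoms: tert-butyl hydroperoxide CC(C)(C)OO
Why: Radical allylic C–H oxidation to the enone takes place at C11H2, the only allylic position that is neither acetoxy-substituted nor neopentyl.

Step 5
Reactants: 7 (1S,6S)-6-[(1S)-1-acetoxyprop-2-en-1-yl]-6-methyl-4-oxocyclohex-2-en-1-yl acetate
Product: 8 cross-conjugated C11-O-trimethylsilyl dienol ether of 7 (C10=C11–C12=C13)
Conditions: TMSOTf, Et3N, CH2Cl2, 0 °C; non-aqueous work-up
Reagents that add atoms: trimethylsilyl triflate C[Si](C)(C)OS(=O)(=O)C(F)(F)F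
Why: Soft enolisation of a cyclohexenone removes the kinetic α′-proton at C10 and spares both acetates, giving the 2-silyloxy-1,3-diene that is nucleophilic at C10.

Step 6
Reactants: 9 propargyl alcohol
Product: 11 (Z)-2-(iodomethylidene)but-3-en-1-ol, via magnesacycle 10 (not isolated)
Conditions: vinylMgBr (2.5 equiv), CuI (10 mol %), THF, −10 °C → rt; then I2, −30 °C
Reagents that add atoms: vinylmagnesium bromide C=C[Mg]Br; iodine [I][I]
Why: Copper-catalysed anti-carbomagnesiation of a propargylic alkoxide puts the vinyl group on the inner alkyne carbon and holds magnesium cis to CH2O in a five-membered chelate, so iodinolysis with retention gives iodine (the later C7) cis to C16.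

Step 7
Reactants: 11 (Z)-2-(iodomethylidene)but-3-en-1-ol
Product: 12 (Z)-tert-butyl{[2-(iodomethylidene)but-3-en-1-yl]oxy}dimethylsilane
Conditions: TBSCl, imidazole, CH2Cl2, 0 °C → rt
Reagents that add atoms: tert-butyldimethylsilyl chloride CC(C)(C)[Si](C)(C)Cl
Why: Standard silylation masks O16, the one oxygen that must stay unacetylated.

Step 8
Reactants: 13 dimethyl (S)-malate
Product: 14 dimethyl (2S,3R)-2-hydroxy-3-methylbutanedioate
Conditions: LDA (2.2 equiv), THF, −78 → −20 °C; MeI, −78 → 0 °C
Reagents that add atoms: iodomethane CI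
Why: Fráter–Seebach alkylation of the chelated alkoxide enolate is anti-selective and sets C17 from the purchased C8 stereocentre.

Step 9
Reactants: 14 dimethyl (2S,3R)-2-hydroxy-3-methylbutanedioate
Product: 15 (2S,3R)-2-hydroxy-3-methylbutanedioic acid
Conditions: KOH, MeOH/H2O, 0 °C → rt; then HCl to pH 1
Reagents that add atoms: potassium hydroxide [K+].[OH-]
Why: Ester saponification gives carboxylates that resist enolisation, so C17 should not epimerise.

Step 10
Reactants: 15 (2S,3R)-2-hydroxy-3-methylbutanedioic acid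
Product: 16 (2R)-2-[(2S,4S)-2-tert-butyl-5-oxo-1,3-dioxolan-4-yl]propanoic acid
Conditions: tBuCHO, TsOH (cat.), H2SO4 (cat.), pentane, reflux, water separator; crystallisation
Reagents that add atoms: pivalaldehyde CC(C)(C)C=O
Why: Thermodynamic acetalisation of the α-hydroxy acid unit (self-regeneration of stereocentres) prefers the five-membered cis-dioxolanone, whose new acetal centre stores the C8 configuration.

Step 11
Reactants: 16 (2R)-2-[(2S,4S)-2-tert-butyl-5-oxo-1,3-dioxolan-4-yl]propanoic acid
Product: 18 (2R)-2-[(2S,4R)-2-tert-butyl-5-oxo-4-(triethylsilyloxymethyl)-1,3-dioxolan-4-yl]propanoic acid, via dilithium hydroxymethyl adduct 17 (not isolated)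
Conditions: LiHMDS (2.1 equiv), THF, −78 °C; CH2O (gas); Et3SiCl (1.05 equiv), −78 °C; pH 4 work-up
Reagents that add atoms: formaldehyde C=O; chlorotriethylsilane CC[Si](CC)(CC)Cl
Why: Aldol hydroxymethylation of the carboxylate-protected dioxolanone enolate occurs anti to the tert-butyl group, so C9 replaces H8 with retention and creates the fully substituted C8.

Step 12
Reactants: 18 (2R)-2-[(2S,4R)-2-tert-butyl-5-oxo-4-(triethylsilyloxymethyl)-1,3-dioxolan-4-yl]propanoic acid
Product: 20 (3R,4R)-4,5-dihydroxy-3-methyl-4-(triethylsilyloxymethyl)oxolan-2-one (anomer mixture), via dioxolan-4-ol 19 (not isolated)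
Conditions: DIBAL-H (2.2 equiv), CH2Cl2, −78 °C; Rochelle salt, then pH 5 buffer
Reagents that add atoms: none
Why: Partial hydride reduction hits only the activated dioxolanone carbonyl C7, because the aluminium carboxylate is inert at −78 °C, after which the hemiacetal sheds pivalaldehyde and the C19 acid captures the freed α-hydroxy aldehyde as a lactol.

Step 13
Reactants: 20 (3R,4R)-4,5-dihydroxy-3-methyl-4-(triethylsilyloxymethyl)oxolan-2-one; 12 (Z)-tert-butyl{[2-(iodomethylidene)but-3-en-1-yl]oxy}dimethylsilane
Product: 23 (3R,4R,5S)-5-[(1Z)-2-(tert-butyldimethylsilyloxymethyl)buta-1,3-dien-1-yl]-4-hydroxy-3-methyl-4-(triethylsilyloxymethyl)oxolan-2-one, via alkenylmagnesium chloride 21 (not isolated), via open hydroxy acid 22 (not isolated)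
Conditions: 12, iPrMgCl·LiCl, THF, −20 °C; 20, LiHMDS (2.0 equiv), MgBr2·OEt2, THF, −78 °C; combine, −78 → −40 °C; pH 4 buffer, rt
Reagents that add atoms: none
Why: Iodine–magnesium exchange with retention is followed by chelation-controlled addition to the ring-opened α-alkoxido aldehyde, where magnesium bridges O7 and O8 and the alkenyl group enters past the small C9H2OSiEt3 arm rather than the branched C17 arm to set C7, and mild acid then closes the γ-lactone with C6, O8 and C18 on one face.

Step 14
Reactants: 23 (3R,4R,5S)-5-[(1Z)-2-(tert-butyldimethylsilyloxymethyl)buta-1,3-dien-1-yl]-4-hydroxy-3-methyl-4-(triethylsilyloxymethyl)oxolan-2-one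
Product: 24 (2S,3S,4R)-2-[(1Z)-2-(tert-butyldimethylsilyloxymethyl)buta-1,3-dien-1-yl]-3-hydroxy-4-methyl-5-oxooxolane-3-carbaldehyde
Conditions: (COCl)2, DMSO, CH2Cl2, −78 → −40 °C; Et3N, −78 → 0 °C
Reagents that add atoms: none
Why: Swern oxidation applied directly to a primary triethylsilyl ether cleaves and oxidises it in one operation, while the primary TBS ether and the tertiary C8 hydroxyl stay untouched.

Step 15
Reactants: 8 cross-conjugated C11-O-trimethylsilyl dienol ether of 7; 24 lactone aldehyde
Product: 25 aldol adduct with the new C9–C10 bond (C9–OH and C8–OH free; 4-acetoxy enone ring; C1 C2 C7 C8 C9 C10 C14 C17 configured as in the target)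
Conditions: MgBr2·OEt2 (3 equiv), CH2Cl2, −78 → −20 °C; citric acid work-up
Reagents that add atoms: none
Why: Chelation-controlled Mukaiyama aldol addition in which MgBr2 ties O8–H and the aldehyde oxygen into a five-membered chelate that is attacked through an open transition state from its C17 side, away from the dienyl-bearing C7, to give the 8,9-syn and 9,10-syn relations, while C10 bonds on the ring face anti to the large C2 side chain, which is also the more stable diequatorial arrangement.

Step 16
Reactants: 25 aldol adduct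
Product: 26 C9 acetate of 25 (triacetate; C8–OH free)
Conditions: Ac2O, pyridine, DMAP (cat.), CH2Cl2, 0 °C → rt
Reagents that add atoms: acetic anhydride CC(=O)OC(C)=O
Why: Selective acylation takes the secondary C9 hydroxyl and leaves the tertiary C8 hydroxyl, which the later etherification needs, unreacted.

Step 17
Reactants: 26 C9 acetate of 25
Product: 27 ten-membered (3Z)-diene macrocycle (C5=C6 trans within the ring with C16 cis to C7; C8–OH free; enone lactone and three acetates in place)
Conditions: second-generation Hoveyda–Grubbs catalyst (10 mol %), 1,4-benzoquinone (20 mol %), toluene (0.5 mM), 80 °C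
Reagents that add atoms: none
Why: Ring-closing metathesis joins the C2 vinyl group to the terminal alkene of the diene, because the trisubstituted C5=C6 is too hindered to take part, loss of ethene drives the closure, and a ten-membered ring accepts the new C3=C4 only as the Z isomer.

Step 18
Reactants: 27 ten-membered (3Z)-diene macrocycle
Product: 28 6-chloro-5,8-epoxy tetracycle (C16 OTBS; C11 enone; all ring stereocentres as in the target)
Conditions: NCS (1.1 equiv), (CF3)2CHOH/CH2Cl2 1:4, −20 → 0 °C, dark
Reagents that add atoms: N-chlorosuccinimide O=C1CCC(=O)N1Cl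
Why: NCS, activated by hydrogen bonding to the fluorinated alcohol, delivers Cl+ to C6 on the outward face of the C5=C6 alkene, which stands roughly perpendicular to the mean plane of the ten-membered ring, and the positive charge develops on C5, which is tertiary and allylic to C3=C4. The C8 hydroxyl, homoallylic to this alkene and held against its inward face, captures C5 while the succinimide anion takes the proton; the closest known reaction type is the 5-endo halo-etherification of homoallylic alcohols, run here transannularly as in cyclisations of trans-cyclodecenes. The only ring closed is the tetrahydrofuran O–C5–C6–C7–C8, by 5-endo-trig attack of oxygen on the chloriranium or allyl cation. C5 is fixed by the six-carbon bridge C4–C3–C2–C1–C10–C9, which can span the new ring only if C4 and C9 are cis, so O8 reaches one alkene face only, and C6 follows from anti addition to the alkene geometry built in with 12 (C16 cis to C7), which places Cl cis to C16. The step needs site selectivity for C5=C6, and the substrate secures it: the C12=C13 enone alkene is electron-poor, C11 carries no methylene yet, and C3=C4 is only disubstituted and deactivated by the C2 acetate. Proton loss from the cation and acetate participation should be outrun by the proximity of O8.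

Step 19
Reactants: 28 6-chloro-5,8-epoxy tetracycle
Product: 29 saturated C11 ketone of 28
Conditions: Cu(OAc)2·H2O (5 mol %), 1,2-bis(diphenylphosphino)benzene (5 mol %), PhSiH3 (1.2 equiv), tBuOH (2 equiv), toluene, rt
Reagents that add atoms: none
Why: Copper hydride 1,4-reduction is specific for the enone, forms its enolate on the C12 side so that the C9 acetate cannot be eliminated, and leaves C3=C4, the esters and the secondary chloride alone.

Step 20
Reactants: 29 saturated C11 ketone of 28
Product: 30 C16 O-TBS ether of the target (C11=C20 methylene installed)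
Conditions: Zn, CH2Br2, TiCl4 (reagent pre-formed in THF at 5 °C), CH2Cl2, 0 °C → rt
Reagents that add atoms: dibromomethane BrCBr
Why: Takai–Lombardo methylenation is non-basic and selective for ketones over esters, so the β-acetoxy ketone should neither epimerise at C10 nor eliminate, and the acetates and lactone survive.

Step 21
Reactants: 30 C16 O-TBS ether of the target
Product: 31 target CNP0408507.1
Conditions: HF·pyridine, pyridine, THF, 0 °C → rt
Reagents that add atoms: none
Why: Buffered fluoride desilylation frees the neopentyl C16 hydroxyl without acyl migration, since no acetate is vicinal to it, and without touching the chloride or the alkenes.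

Compound list
1 | methacrolein | C=C(C)C=O | starting material
2 | (E)-1-(trimethylsilyloxy)buta-1,3-diene | C=C/C=C/O[Si](C)(C)C | starting material
3 | (1R,2S)-1-methyl-2-(trimethylsilyloxy)cyclohex-3-ene-1-carbaldehyde | C1C=C[C@H](O[Si](C)(C)C)[C@](C)(C=O)C1 | intermediate
4 | (1R,2S)-2-hydroxy-1-methylcyclohex-3-ene-1-carbaldehyde | C1C=C[C@H](O)[C@](C)(C=O)C1 | intermediate
5 | (1S,6S)-6-[(1S)-1-hydroxyprop-2-en-1-yl]-6-methylcyclohex-2-en-1-ol | C1C=C[C@H](O)[C@](C)([C@@H](O)C=C)C1 | intermediate
6 | (1S,6S)-6-[(1S)-1-acetoxyprop-2-en-1-yl]-6-methylcyclohex-2-en-1-yl acetate | C1C=C[C@H](OC(C)=O)[C@](C)([C@@H](OC(C)=O)C=C)C1 | intermediate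
7 | (1S,6S)-6-[(1S)-1-acetoxyprop-2-en-1-yl]-6-methyl-4-oxocyclohex-2-en-1-yl acetate | O=C1C=C[C@H](OC(C)=O)[C@](C)([C@@H](OC(C)=O)C=C)C1 | intermediate
8 | cross-conjugated C11-O-trimethylsilyl dienol ether of 7 | C[Si](C)(C)OC=1C=C[C@H](OC(C)=O)[C@](C)([C@@H](OC(C)=O)C=C)C=1 | intermediate
9 | propargyl alcohol | C#CCO | starting material
10 | 4-vinyl-1-oxa-2-magnesacyclopent-3-ene (chelated alkenylmagnesium alkoxide) | C=CC1=C[Mg]OC1 | intermediate
11 | (Z)-2-(iodomethylidene)but-3-en-1-ol | OC/C(C=C)=C\I | intermediate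
12 | (Z)-tert-butyl{[2-(iodomethylidene)but-3-en-1-yl]oxy}dimethylsilane | CC(C)(C)[Si](C)(C)OC/C(C=C)=C\I | intermediate
13 | dimethyl (S)-malate | COC(=O)C[C@H](O)C(=O)OC | starting material
14 | dimethyl (2S,3R)-2-hydroxy-3-methylbutanedioate | COC(=O)[C@H](C)[C@H](O)C(=O)OC | intermediate
15 | (2S,3R)-2-hydroxy-3-methylbutanedioic acid | OC(=O)[C@H](C)[C@H](O)C(=O)O | intermediate
16 | (2R)-2-[(2S,4S)-2-tert-butyl-5-oxo-1,3-dioxolan-4-yl]propanoic acid | OC(=O)[C@H](C)[C@@H]1O[C@H](C(C)(C)C)OC1=O | intermediate
17 | dilithium salt of the C8-hydroxymethylated dioxolanone acid | [Li]OC(=O)[C@H](C)[C@]1(CO[Li])O[C@H](C(C)(C)C)OC1=O | intermediate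
18 | (2R)-2-[(2S,4R)-2-tert-butyl-5-oxo-4-(triethylsilyloxymethyl)-1,3-dioxolan-4-yl]propanoic acid | OC(=O)[C@H](C)[C@]1(CO[Si](CC)(CC)CC)O[C@H](C(C)(C)C)OC1=O | intermediate
19 | dioxolan-4-ol from reduction of 18 (hemiacetal carbon unassigned) | OC(=O)[C@H](C)[C@]1(CO[Si](CC)(CC)CC)O[C@H](C(C)(C)C)OC1O | intermediate
20 | (3R,4R)-4,5-dihydroxy-3-methyl-4-(triethylsilyloxymethyl)oxolan-2-one, anomer mixture | O[C@@]1(CO[Si](CC)(CC)CC)[C@@H](C)C(=O)OC1O | intermediate
21 | (Z)-[2-(tert-butyldimethylsilyloxymethyl)buta-1,3-dien-1-yl]magnesium chloride | CC(C)(C)[Si](C)(C)OC/C(C=C)=C\[Mg]Cl | intermediate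
22 | open C7,C8-dihydroxy acid (C7 allylic alcohol, C19 acid) | OC(=O)[C@H](C)[C@@](O)(CO[Si](CC)(CC)CC)[C@@H](O)/C=C(\CO[Si](C)(C)C(C)(C)C)C=C | intermediate
23 | (3R,4R,5S)-5-[(1Z)-2-(tert-butyldimethylsilyloxymethyl)buta-1,3-dien-1-yl]-4-hydroxy-3-methyl-4-(triethylsilyloxymethyl)oxolan-2-one | O[C@@]1(CO[Si](CC)(CC)CC)[C@@H](C)C(=O)O[C@H]1/C=C(\CO[Si](C)(C)C(C)(C)C)C=C | intermediate
24 | (2S,3S,4R)-2-[(1Z)-2-(tert-butyldimethylsilyloxymethyl)buta-1,3-dien-1-yl]-3-hydroxy-4-methyl-5-oxooxolane-3-carbaldehyde | O[C@@]1(C=O)[C@@H](C)C(=O)O[C@H]1/C=C(\CO[Si](C)(C)C(C)(C)C)C=C | intermediate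
25 | aldol adduct, C9–C10 joined, 8,9-diol, 4-acetoxy enone | O=C1C=C[C@H](OC(C)=O)[C@](C)([C@@H](OC(C)=O)C=C)[C@H]1[C@H](O)[C@]2(O)[C@@H](C)C(=O)O[C@H]2/C=C(\CO[Si](C)(C)C(C)(C)C)C=C | intermediate
26 | C9 acetate of 25 | O=C1C=C[C@H](OC(C)=O)[C@](C)([C@@H](OC(C)=O)C=C)[C@H]1[C@H](OC(C)=O)[C@]2(O)[C@@H](C)C(=O)O[C@H]2/C=C(\CO[Si](C)(C)C(C)(C)C)C=C | intermediate
27 | ten-membered macrocycle, C3=C4 Z, C5=C6 trans within the ring, C8–OH free | O=C1C=C[C@H](OC(C)=O)[C@]2(C)[C@@H](OC(C)=O)/C=C\C(CO[Si](C)(C)C(C)(C)C)=C\[C@@H]3OC(=O)[C@H](C)[C@@]3(O)[C@@H](OC(C)=O)[C@@H]12 | intermediate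
28 | 6-chloro-5,8-epoxy tetracycle, C16 OTBS, C11 enone | O=C1C=C[C@H](OC(C)=O)[C@]2(C)[C@@H](OC(C)=O)/C=C\[C@]3(CO[Si](C)(C)C(C)(C)C)O[C@]4([C@@H](C)C(=O)O[C@H]4[C@H]3Cl)[C@@H](OC(C)=O)[C@@H]12 | intermediate
29 | saturated C11 ketone of 28 | O=C1CC[C@H](OC(C)=O)[C@]2(C)[C@@H](OC(C)=O)/C=C\[C@]3(CO[Si](C)(C)C(C)(C)C)O[C@]4([C@@H](C)C(=O)O[C@H]4[C@H]3Cl)[C@@H](OC(C)=O)[C@@H]12 | intermediate
30 | C16 O-TBS ether of the target | C=C1CC[C@H](OC(C)=O)[C@]2(C)[C@@H](OC(C)=O)/C=C\[C@]3(CO[Si](C)(C)C(C)(C)C)O[C@]4([C@@H](C)C(=O)O[C@H]4[C@H]3Cl)[C@@H](OC(C)=O)[C@@H]12 | intermediate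
31 | CNP0408507.1 | C=C1CC[C@H](OC(C)=O)[C@]2(C)[C@@H](OC(C)=O)/C=C\[C@]3(CO)O[C@]4([C@@H](C)C(=O)O[C@H]4[C@H]3Cl)[C@@H](OC(C)=O)[C@@H]12 | target

Total step count: 21. Longest linear sequence: 14 steps (steps 8–21, from dimethyl (S)-malate).

Steps most likely to fail

1. Step 15 (fragment union). The new bond joins two carbons that each sit next to a fully substituted centre. Addition may therefore be slower than hydrolysis of the dienol ether, and the open transition state may lose its facial bias at C9 or revert by retro-aldol cleavage. The fallback sets out from 8. Bromination with NBS in THF at −78 °C should give the α′-bromo enone F1. CrCl2 with catalytic LiI in THF, in the presence of 24, should then turn F1 into a trivalent chromium enolate, which adds in a Reformatsky-type reaction through a closed and practically irreversible transition state under neutral conditions. This line comes back to the route at 25.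

2. Step 17 (macrocyclisation). Oligomerisation, resting of the catalyst as a stabilised vinylcarbene on the diene, or an unfavourable rotamer about C8–C9 may prevent closure of the strained ring. The fallback sets out from 25 and changes the substrate design. Condensation with PhB(OH)2 (toluene, molecular sieves) should tie O8 and O9 into the cyclic phenylboronate F2, which holds the two chain ends gauche. Ring-closing metathesis of this locked triene should give the macrocyclic boronate F3. Neutral exchange with pinacol should release the macrocyclic 8,9-diol F4. Selective acetylation of its secondary C9 hydroxyl (Ac2O, pyridine, DMAP) comes back to the route at 27.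

3. Step 18 (key step). Chlorination may occur at C3=C4, the C5 cation may lose a proton to give an allylic chloride, or the C2 acetate may capture the cation before O8 does. The fallback sets out from 27 and separates C–Cl formation from C–O closure. Anti-dichlorination of the trisubstituted alkene with Et4NCl3 in CH2Cl2 should give the 5,6-dichloride F5, whose C6–Cl bond again comes from attack on the outer face. Ionisation of its tertiary allylic C5–Cl bond with AgOTf and 2,6-di-tert-butylpyridine should then let O8 trap the cation transannularly. The configuration at C5 is again dictated by the bridge. This line comes back to the route at 28.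

Further compounds
F1 | step 15 | α′-bromo enone (C10–Br anti to the C2 side chain) | O=C1C=C[C@H](OC(C)=O)[C@](C)([C@@H](OC(C)=O)C=C)[C@H]1Br
F2 | step 17 | cyclic phenylboronate of the 8,9-diol 25 | O=C1C=C[C@H](OC(C)=O)[C@](C)([C@@H](OC(C)=O)C=C)[C@H]1[C@@H]3OB(c4ccccc4)O[C@]32[C@@H](C)C(=O)O[C@H]2/C=C(\CO[Si](C)(C)C(C)(C)C)C=C
F3 | step 17 | macrocyclic 8,9-phenylboronate | O=C1C=C[C@H](OC(C)=O)[C@]2(C)[C@@H](OC(C)=O)/C=C\C(CO[Si](C)(C)C(C)(C)C)=C\[C@@H]3OC(=O)[C@H](C)[C@]34OB(c5ccccc5)O[C@H]4[C@@H]12
F4 | step 17 | macrocyclic 8,9-diol | O=C1C=C[C@H](OC(C)=O)[C@]2(C)[C@@H](OC(C)=O)/C=C\C(CO[Si](C)(C)C(C)(C)C)=C\[C@@H]3OC(=O)[C@H](C)[C@@]3(O)[C@@H](O)[C@@H]12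
F5 | step 18 | macrocyclic 5,6-dichloride | O=C1C=C[C@H](OC(C)=O)[C@]2(C)[C@@H](OC(C)=O)/C=C\[C@@](Cl)(CO[Si](C)(C)C(C)(C)C)[C@H](Cl)[C@@H]3OC(=O)[C@H](C)[C@@]3(O)[C@@H](OC(C)=O)[C@@H]12
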